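Ring A of the target is an acylphloroglucinol: oxygen sits on C5, C7 and C8a, and C4a carries the C4 carbonyl. Everything rests on cutting the C4a–C8a bond, which turns ring A into a methyl 3,5,7-trioxoheptanoate chain attached through its C7 carbonyl to C4 of a ring B benzoxepinone that already holds the isopropylidene enol ether. Mg(OMe)2 folds this tetraketo ester in the Claisen mode and delivers the whole aromatic ring A in one operation. The chain is brought in as a dioxinone and unmasked thermally without acid or base; afterwards only pyranone closure and sigmatropic decoration of ring A, steered by the chelated 5-OH, remain.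

Key step: step 8

Assumption: compounds 6, 10, 11 and 12 are drawn as ketones but are enolized and racemic at C4 of the benzoxepinone; that centre vanishes in step 9, and the target has no stereocentre and no alkene geometry to set.

Step 1
Reactants: 1 3-methylbuta-1,2-diene
Product: 2 1,2-dibromo-3-methylbut-2-ene
Conditions: Br2 (1.0 equiv), CH2Cl2, −78 °C → rt, dark; then 40 °C until the allylic isomers have equilibrated
Reagents that add atoms: bromine, BrBr
Why: Electrophilic bromination of an allene puts bromine on the central carbon, and the tertiary allylic bromide formed first should rearrange to the more substituted alkene 2; either isomer gives the same product in step 2 (SN2 or SN2′).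

Step 2
Reactants: 3 1-(2-hydroxy-4,5-dimethoxyphenyl)ethanone; 2 1,2-dibromo-3-methylbut-2-ene
Product: 4 4-bromo-1-(2-hydroxy-4,5-dimethoxyphenyl)-5-methylhex-4-en-1-one
Conditions: 3, LiN(iPr)2 (2.2 equiv), THF, −78 → 0 °C; then 2 (1.1 equiv), −78 °C → rt; aq. NH4Cl
Reagents that add atoms: none
Why: Dianion alkylation of a 2-hydroxyacetophenone: the phenoxide is inert at low temperature, the more basic enolate carbon displaces the allylic bromide, and the vinylic bromide does not react.

Step 3
Reactants: 4 4-bromo-1-(2-hydroxy-4,5-dimethoxyphenyl)-5-methylhex-4-en-1-one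
Product: 5 7,8-dimethoxy-2-(propan-2-ylidene)-3,4-dihydro-1-benzoxepin-5(2H)-one
Conditions: CuI (10 mol%), 1,10-phenanthroline (20 mol%), Cs2CO3 (2 equiv), toluene, 110 °C
Reagents that add atoms: none
Why: Ullmann-type copper-catalysed intramolecular O-vinylation: carbonate deprotonates only the phenol, and CuI/phenanthroline couples the phenoxide with the vinyl bromide to close the seven-membered aryl enol ether.

Step 4
Reactants: 5 7,8-dimethoxy-2-(propan-2-ylidene)-3,4-dihydro-1-benzoxepin-5(2H)-one
Product: 6 4-acetyl-7,8-dimethoxy-2-(propan-2-ylidene)-3,4-dihydro-1-benzoxepin-5(2H)-one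
Conditions: MgBr2·OEt2 (2.5 equiv), i-Pr2NEt (3 equiv), 1-acetylbenzotriazole (1.2 equiv), CH2Cl2, rt; pH 7 buffer
Reagents that add atoms: 1-acetyl-1H-benzotriazole, CC(=O)n1nnc2ccccc12
Why: Soft-enolization crossed Claisen acylation: C4 is the only enolizable position, it is C-acetylated by the acylbenzotriazole, and chelation of the β-diketone by magnesium stops a second acylation.

Step 5
Reactants: 7 2,2,6-trimethyl-4H-1,3-dioxin-4-one
Product: 8 (2,2-dimethyl-4-oxo-4H-1,3-dioxin-6-yl)acetic acid
Conditions: LiN(iPr)2 (1.1 equiv), THF, −78 °C; CO2 (gas), −78 °C; cold 1 M HCl, extraction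
Reagents that add atoms: carbon dioxide, O=C=O
Why: γ-Deprotonation gives the vinylogous enolate of the dioxinone, which is carboxylated at the exocyclic carbon.

Step 6
Reactants: 6 4-acetyl-7,8-dimethoxy-2-(propan-2-ylidene)-3,4-dihydro-1-benzoxepin-5(2H)-one; 8 (2,2-dimethyl-4-oxo-4H-1,3-dioxin-6-yl)acetic acid
Product: 10 6-{4-[7,8-dimethoxy-5-oxo-2-(propan-2-ylidene)-2,3,4,5-tetrahydro-1-benzoxepin-4-yl]-2,4-dioxobutyl}-2,2-dimethyl-4H-1,3-dioxin-4-one, via acid chloride 9 (not isolated)
Conditions: 8, (COCl)2 (1.1 equiv), DMF (cat.), CH2Cl2, 0 °C, then evaporation; 6 (2.2 equiv), LiN(iPr)2 (4.5 equiv), THF, −78 → 0 °C; 9 added at −78 °C; AcOH, −78 °C; excess 6 recovered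
Reagents that add atoms: none
Why: Terminal-carbon acylation of a β-diketone dianion (Hauser–Harris type, as used for diketo-dioxinones): an ester of 8 would only be deprotonated at its doubly activated CH2, whereas 9 is turned by the first equivalent of dianion into the conjugated ketene, which the second equivalent captures at carbon.

Step 7
Reactants: 10 6-{4-[7,8-dimethoxy-5-oxo-2-(propan-2-ylidene)-2,3,4,5-tetrahydro-1-benzoxepin-4-yl]-2,4-dioxobutyl}-2,2-dimethyl-4H-1,3-dioxin-4-one
Product: 11 methyl 7-[7,8-dimethoxy-5-oxo-2-(propan-2-ylidene)-2,3,4,5-tetrahydro-1-benzoxepin-4-yl]-3,5,7-trioxoheptanoate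
Conditions: MeOH (30 equiv), toluene, 100 °C (sealed tube), 1 h; evaporation, crude used at once
Reagents that add atoms: methanol, CO
Why: Thermal retro-hetero-Diels–Alder fragmentation of the dioxinone releases acetone and an acylketene that methanol traps as the β-keto methyl ester; the medium is neutral, so the polyketone should reach step 8 uncyclized.

Step 8
Reactants: 11 methyl 7-[7,8-dimethoxy-5-oxo-2-(propan-2-ylidene)-2,3,4,5-tetrahydro-1-benzoxepin-4-yl]-3,5,7-trioxoheptanoate
Product: 12 7,8-dimethoxy-2-(propan-2-ylidene)-4-(2,4,6-trihydroxybenzoyl)-3,4-dihydro-1-benzoxepin-5(2H)-one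
Conditions: Mg(OMe)2 (8 equiv), MeOH, rt → 60 °C, argon; then aq. NH4Cl, 0 °C
Reagents that add atoms: none
Why: Mg(OMe)2 turns 11 into a chelated polyenolate in which the carbanion at chain C6 (between the C5 and C7 carbonyls, the future C4a) adds to the ester carbon C1 (the future C8a), methoxide leaves, and the 2-acylcyclohexane-1,3,5-trione enolizes to the phloroglucinol. The closest known reaction type is the Mg(OMe)2-mediated Claisen cyclization of 3,5,7-triketo esters, and of their pyranone lactones, to acylphloroglucinols. Ring A closes by 6-exo-trig attack on the ester carbonyl (enolendo when the C5–C6 enolate is the nucleophile). No stereocentre is formed. The step needs Claisen folding rather than aldol closure (C2 onto C7, or C4 onto the benzoxepinone ketone) or lactonization: the 2-substituted β-diketone made of C7 and the benzoxepinone ketone is held as an enolate chelated by magnesium, so neither ketone is an acceptor, the ester is the only carbonyl that is not enolized, and aromatization pulls the equilibrium toward ring A.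

Step 9
Reactants: 12 7,8-dimethoxy-2-(propan-2-ylidene)-4-(2,4,6-trihydroxybenzoyl)-3,4-dihydro-1-benzoxepin-5(2H)-one
Product: 13 5,7-dihydroxy-4′,5′-dimethoxyflavone bridged from C3 to C2′ by CH2–C(=CMe2)–O (oxepine ring)
Conditions: pyridinium p-toluenesulfonate (10 mol%), 4 Å molecular sieves, THF–toluene, 60 °C
Reagents that add atoms: none
Why: Cyclodehydration of a 2-hydroxyaryl 1,3-diketone (flavone synthesis): either of the two equivalent ortho hydroxyls adds to the benzoxepinone ketone and the hemiketal loses water, under acid weak and dry enough to spare the aryl enol ether.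

Step 10
Reactants: 13 oxepine-bridged 5,7-dihydroxyflavone
Product: 14 7-O-(2-methylbut-3-yn-2-yl) ether of 13
Conditions: 3-chloro-3-methylbut-1-yne (1.5 equiv), K2CO3 (2 equiv), KI (cat.), CuI (cat.), acetone, 50 °C, argon
Reagents that add atoms: 3-chloro-3-methylbut-1-yne, CC(C)(Cl)C#C
Why: Copper-assisted propargylic etherification goes to the acidic 7-OH alone, because the 5-OH is hydrogen-bonded to the C4 carbonyl.

Step 11
Reactants: 14 7-O-(2-methylbut-3-yn-2-yl) ether of 13
Product: 15 5-O-allyl 7-O-(2-methylbut-3-yn-2-yl) diether of 13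
Conditions: allyl bromide (2 equiv), K2CO3 (3 equiv), DMF, 60 °C
Reagents that add atoms: 3-bromoprop-1-ene, C=CCBr
Why: Williamson O-allylation of the chelated 5-OH under more forcing conditions; it is the only acidic group left.

Step 12
Reactants: 15 5-O-allyl 7-O-(2-methylbut-3-yn-2-yl) diether of 13
Product: 17 6-allyl-5-hydroxy flavone with a 2,2-dimethyl-2H-pyran fused at O7 and C8, via chromene allyl ether 16 (not isolated)
Conditions: N,N-diethylaniline, 140 °C, then 195 °C, argon; direct chromatography (no acid wash)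
Reagents that add atoms: none
Why: Two aromatic Claisen rearrangements in sequence: the tertiary propargyl ether shifts first to C8 (the position favoured in chromones without a free 5-OH) and closes to the dimethylchromene by 1,5-hydrogen shift and oxa-6π electrocyclization, after which the 5-O-allyl group has only C6 as ortho terminus.

Step 13
Reactants: 17 6-allyl-5-hydroxy pyranoflavone
Product: 18 6-allyl-5-methoxy pyranoflavone
Conditions: MeI (5 equiv), Cs2CO3 (3 equiv), DMF, 40 °C
Reagents that add atoms: iodomethane, CI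
Why: Williamson O-methylation of the hindered, chelated 5-OH; every other oxygen is already capped.

Step 14
Reactants: 18 6-allyl-5-methoxy pyranoflavone
Product: 19 target CNP0192589.0
Conditions: 2-methylbut-2-ene (excess), second-generation Grubbs catalyst RuCl2(H2IMes)(PCy3)(=CHPh) (5 mol%), CH2Cl2, 40 °C
Reagents that add atoms: 2-methylbut-2-ene, CC=C(C)C
Why: Olefin cross-metathesis of the terminal allyl group with excess 2-methylbut-2-ene gives the prenyl group, while the tetrasubstituted enol ether and the hindered chromene double bond are poor metathesis partners.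

Compound list
1 | 3-methylbuta-1,2-diene | CC(C)=C=C | starting material
2 | 1,2-dibromo-3-methylbut-2-ene | CC(C)=C(Br)CBr | intermediate
3 | 1-(2-hydroxy-4,5-dimethoxyphenyl)ethanone | CC(=O)c1cc(OC)c(OC)cc1O | starting material
4 | 4-bromo-1-(2-hydroxy-4,5-dimethoxyphenyl)-5-methylhex-4-en-1-one | CC(C)=C(Br)CCC(=O)c1cc(OC)c(OC)cc1O | intermediate
5 | 7,8-dimethoxy-2-(propan-2-ylidene)-3,4-dihydro-1-benzoxepin-5(2H)-one | COc1cc2OC(=C(C)C)CCC(=O)c2cc1OC | intermediate
6 | 4-acetyl-7,8-dimethoxy-2-(propan-2-ylidene)-3,4-dihydro-1-benzoxepin-5(2H)-one (racemic) | CC(=O)C1CC(=C(C)C)Oc2cc(OC)c(OC)cc2C1=O | intermediate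
7 | 2,2,6-trimethyl-4H-1,3-dioxin-4-one | CC1=CC(=O)OC(C)(C)O1 | starting material
8 | (2,2-dimethyl-4-oxo-4H-1,3-dioxin-6-yl)acetic acid | OC(=O)CC1=CC(=O)OC(C)(C)O1 | intermediate
9 | (2,2-dimethyl-4-oxo-4H-1,3-dioxin-6-yl)acetyl chloride | ClC(=O)CC1=CC(=O)OC(C)(C)O1 | intermediate (not isolated)
10 | 6-{4-[7,8-dimethoxy-5-oxo-2-(propan-2-ylidene)-2,3,4,5-tetrahydro-1-benzoxepin-4-yl]-2,4-dioxobutyl}-2,2-dimethyl-4H-1,3-dioxin-4-one (racemic) | CC1(C)OC(=O)C=C(CC(=O)CC(=O)C2CC(=C(C)C)Oc3cc(OC)c(OC)cc3C2=O)O1 | intermediate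
11 | methyl 7-[7,8-dimethoxy-5-oxo-2-(propan-2-ylidene)-2,3,4,5-tetrahydro-1-benzoxepin-4-yl]-3,5,7-trioxoheptanoate (racemic) | COC(=O)CC(=O)CC(=O)CC(=O)C1CC(=C(C)C)Oc2cc(OC)c(OC)cc2C1=O | intermediate
12 | 7,8-dimethoxy-2-(propan-2-ylidene)-4-(2,4,6-trihydroxybenzoyl)-3,4-dihydro-1-benzoxepin-5(2H)-one (racemic) | Oc1cc(O)c(c(O)c1)C(=O)C1CC(=C(C)C)Oc2cc(OC)c(OC)cc2C1=O | intermediate
13 | 5,7-dihydroxy-4′,5′-dimethoxyflavone bridged from C3 to C2′ by CH2–C(=CMe2)–O | COc1cc2c(cc1OC)-c1oc3cc(O)cc(O)c3c(=O)c1CC(=C(C)C)O2 | intermediate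
14 | 7-O-(2-methylbut-3-yn-2-yl) ether of 13 | COc1cc2c(cc1OC)-c1oc3cc(OC(C)(C)C#C)cc(O)c3c(=O)c1CC(=C(C)C)O2 | intermediate
15 | 5-O-allyl 7-O-(2-methylbut-3-yn-2-yl) diether of 13 | COc1cc2c(cc1OC)-c1oc3cc(OC(C)(C)C#C)cc(OCC=C)c3c(=O)c1CC(=C(C)C)O2 | intermediate
16 | 5-allyloxy flavone with 2,2-dimethyl-2H-pyran fused at O7 and C8 | COc1cc2c(cc1OC)-c1oc3c4c(cc(OCC=C)c3c(=O)c1CC(=C(C)C)O2)OC(C)(C)C=C4 | intermediate (not isolated)
17 | 6-allyl-5-hydroxy flavone with 2,2-dimethyl-2H-pyran fused at O7 and C8 | COc1cc2c(cc1OC)-c1oc3c4c(c(CC=C)c(O)c3c(=O)c1CC(=C(C)C)O2)OC(C)(C)C=C4 | intermediate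
18 | 6-allyl-5-methoxy flavone with 2,2-dimethyl-2H-pyran fused at O7 and C8 | COc1cc2c(cc1OC)-c1oc3c4c(c(CC=C)c(OC)c3c(=O)c1CC(=C(C)C)O2)OC(C)(C)C=C4 | intermediate
19 | CNP0192589.0 (5-methoxy-6-prenyl analogue of 18; no stereocentre) | COc1cc2c(cc1OC)-c1oc3c4c(c(CC=C(C)C)c(OC)c3c(=O)c1CC(=C(C)C)O2)OC(C)(C)C=C4 | target

Total step count: 14. Longest linear sequence: 13 steps (steps 1–4 and 6–14, from 3-methylbuta-1,2-diene); step 5 is a one-step branch.

Steps most likely to fail

Step 8. The polyenolate may fold the wrong way (aldol closure of C2 onto C7 or of C4 onto the benzoxepinone ketone, or lactonization to a 4-hydroxypyranone), or methoxide may cleave the 2-substituted β-diketone in a retro-Claisen reaction. The fallback brings ring A in preformed instead of folding it, and sets out from 5. 2,4,6-Trihydroxybenzoic acid is per-allylated (allyl bromide, K2CO3, DMF) to allyl 2,4,6-tris(allyloxy)benzoate F1, saponified (LiOH, THF–water) to 2,4,6-tris(allyloxy)benzoic acid F2, and converted with (COCl)2 into 2,4,6-tris(allyloxy)benzoyl chloride F3. Soft-enolization C-acylation of 5 with it (MgBr2·OEt2, i-Pr2NEt, CH2Cl2) should give 7,8-dimethoxy-2-(propan-2-ylidene)-4-[2,4,6-tris(allyloxy)benzoyl]-3,4-dihydro-1-benzoxepin-5(2H)-one F4. Pd(PPh3)4 (zerovalent palladium) with morpholine then removes the three allyl groups under neutral conditions, and the route is rejoined at 12.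

Step 6. Proton transfer from the doubly activated methylene of the acyl donor may simply quench the dianion, and the ketene may dimerize or acylate on oxygen. The fallback replaces the polyanion by a neutral Mukaiyama-type acylation and sets out from 6. Et3N and TMSCl give 4-acetyl-7,8-dimethoxy-2-(propan-2-ylidene)-5-(trimethylsilyloxy)-2,3-dihydro-1-benzoxepine F5, and LiN(iPr)2 followed by TMSCl gives the 1,3-bis(silyl enol ether) 7,8-dimethoxy-2-(propan-2-ylidene)-5-(trimethylsilyloxy)-4-[1-(trimethylsilyloxy)ethenyl]-2,3-dihydro-1-benzoxepine F6. This diene should be acylated at its terminal carbon by 9 in CH2Cl2 (−78 → 20 °C, no base); work-up with aq. NaHCO3 removes the silyl groups, and the route is rejoined at 10.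

Step 3. Oxidative addition at the fully substituted vinyl bromide may be slow, and the ketone may couple through its enolate oxygen in a five-membered ring closure to a dihydrofuran. The fallback closes the ring by allylic substitution and makes the enol ether by isomerization, setting out from 3. The dianion of 3 (LiN(iPr)2, THF) is alkylated with excess (E)-1,4-dibromo-2-methylbut-2-ene at the less hindered CH2Br to give (E)-6-bromo-1-(2-hydroxy-4,5-dimethoxyphenyl)-5-methylhex-4-en-1-one F7. Pd(PPh3)4 (zerovalent palladium) and K2CO3 in THF should close the seven-membered ring by intramolecular O-allylation at the inner allyl terminus, giving 7,8-dimethoxy-2-(prop-1-en-2-yl)-3,4-dihydro-1-benzoxepin-5(2H)-one F8 (racemic). RuHCl(CO)(PPh3)3 in toluene at 100 °C then moves the allyl-ether double bond into conjugation with oxygen, and the route is rejoined at 5.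

Further compounds
F1 | step 8 | allyl 2,4,6-tris(allyloxy)benzoate | C=CCOC(=O)c1c(OCC=C)cc(OCC=C)cc1OCC=C
F2 | step 8 | 2,4,6-tris(allyloxy)benzoic acid | OC(=O)c1c(OCC=C)cc(OCC=C)cc1OCC=C
F3 | step 8 | 2,4,6-tris(allyloxy)benzoyl chloride | ClC(=O)c1c(OCC=C)cc(OCC=C)cc1OCC=C
F4 | step 8 | 7,8-dimethoxy-2-(propan-2-ylidene)-4-[2,4,6-tris(allyloxy)benzoyl]-3,4-dihydro-1-benzoxepin-5(2H)-one (racemic) | C=CCOc1cc(OCC=C)c(C(=O)C2CC(=C(C)C)Oc3cc(OC)c(OC)cc3C2=O)c(OCC=C)c1
F5 | step 6 | 4-acetyl-7,8-dimethoxy-2-(propan-2-ylidene)-5-(trimethylsilyloxy)-2,3-dihydro-1-benzoxepine | COc1cc2OC(=C(C)C)CC(C(C)=O)=C(O[Si](C)(C)C)c2cc1OC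
F6 | step 6 | 7,8-dimethoxy-2-(propan-2-ylidene)-5-(trimethylsilyloxy)-4-[1-(trimethylsilyloxy)ethenyl]-2,3-dihydro-1-benzoxepine | COc1cc2OC(=C(C)C)CC(C(=C)O[Si](C)(C)C)=C(O[Si](C)(C)C)c2cc1OC
F7 | step 3 | (E)-6-bromo-1-(2-hydroxy-4,5-dimethoxyphenyl)-5-methylhex-4-en-1-one | BrC/C(C)=C/CCC(=O)c1cc(OC)c(OC)cc1O
F8 | step 3 | 7,8-dimethoxy-2-(prop-1-en-2-yl)-3,4-dihydro-1-benzoxepin-5(2H)-one (racemic) | COc1cc2OC(CCC(=O)c2cc1OC)C(C)=C
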